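## Retrosynthetic overview

1. Target 16 ⇐ 15 by one-pot methanolysis of one aryl acetate and two aryl TBS ethers.
2. C5=C6 ⇐ E-selective olefin cross-metathesis of propenyl arene 9 with (R)-homoallylic alcohol 14 (C3 from Brown allylboration of aldehyde 12).
3. Key step: the C7–C3' bond and the C7 stereocentre ⇐ aromatic Claisen rearrangement of aryl allyl ether 7 with 1,3-chirality transfer. The cinnamoyl group blocks the second ortho position, so the biomimetic Friedel–Crafts/quinone-methide alkylation, with its C3'/C5' and C7-epimer mixtures, is avoided.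
4. Ether 7 ⇐ Mitsunobu inversion of CBS-derived (R)-allylic alcohol 4 by the chelated 2'-OH of 4'-O-TBS-cardamonin 6.
5. No ring is built: rings A and B arrive with cardamonin 5, the two 4-oxyphenyl rings with 1 and 10.

Assumption: the heptanoid chain is numbered C1–C7 (C7 = diarylmethine carbon, C3 = carbinol), which makes the target (3R,7S); compounds 1, 5, 10, 11 and (−)-B-allyldiisopinocampheylborane (1 M in pentane) are purchased.

## Route

Step 1
Reactants: 1 (E)-4-(4-hydroxyphenyl)but-3-en-2-one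
Product: 2 4-[(1E)-3-oxobut-1-en-1-yl]phenyl acetate
Conditions: Ac2O, pyridine, 4-(dimethylamino)pyridine (cat.), CH2Cl2, 0 °C to rt
Reagents that add atoms: acetic anhydride, CC(=O)OC(C)=O
Why: Phenol O-acetylation; the acetate makes the styrene electron-poor enough to suppress allyl-cation formation in steps 4 and 5 and is removed in step 9 together with the silyl ethers.

Step 2
Reactants: 2 4-[(1E)-3-oxobut-1-en-1-yl]phenyl acetate
Product: 4 4-[(1E,3R)-3-hydroxybut-1-en-1-yl]phenyl acetate, via catechol borate 3 (not isolated)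
Conditions: (S)-Me-CBS [(S)-1-methyl-3,3-diphenyltetrahydro-1H,3H-pyrrolo[1,2-c][1,3,2]oxazaborole] (15 mol %), catecholborane, PhMe, −78 °C; then MeOH, pH 7 buffer
Reagents that add atoms: none
Why: Corey–Bakshi–Shibata reduction: the enone binds the oxazaborolidine with the styryl group as the large substituent, so hydride goes to the face that gives the (R)-carbinol (as borate 3, freed on quench), while the aryl acetate and the C=C are untouched at −78 °C.

Step 3
Reactants: 5 cardamonin [(E)-1-(2,4-dihydroxy-6-methoxyphenyl)-3-phenylprop-2-en-1-one]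
Product: 6 (E)-1-[4-(tert-butyldimethylsilyloxy)-2-hydroxy-6-methoxyphenyl]-3-phenylprop-2-en-1-one
Conditions: TBSCl (1.05 equiv), imidazole, DMF, 0 °C
Reagents that add atoms: tert-butyldimethylsilyl chloride, CC(C)(C)[Si](C)(C)Cl
Why: Selective silylation: the 4'-OH is free and the more acidic one, while the 2'-OH is tied up in a hydrogen bond to the ketone and stays free for step 4.

Step 4
Reactants: 6 (E)-1-[4-(tert-butyldimethylsilyloxy)-2-hydroxy-6-methoxyphenyl]-3-phenylprop-2-en-1-one; 4 4-[(1E,3R)-3-hydroxybut-1-en-1-yl]phenyl acetate (1.2 equiv)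
Product: 7 4-[(1E,3S)-3-{5-(tert-butyldimethylsilyloxy)-3-methoxy-2-[(E)-3-phenylprop-2-enoyl]phenoxy}but-1-en-1-yl]phenyl acetate
Conditions: PPh3, DIAD, PhMe, 0 °C to rt
Reagents that add atoms: none
Why: Mitsunobu etherification: the 2'-phenol displaces the oxyphosphonium of 4 by SN2 with inversion (R to S), and the acetoxy group and the non-polar solvent disfavour the ionisation that would cause racemisation or SN2' attack.

Step 5
Reactants: 7 4-[(1E,3S)-3-{5-(tert-butyldimethylsilyloxy)-3-methoxy-2-[(E)-3-phenylprop-2-enoyl]phenoxy}but-1-en-1-yl]phenyl acetate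
Product: 9 4-[(1S,2E)-1-{6-(tert-butyldimethylsilyloxy)-2-hydroxy-4-methoxy-3-[(E)-3-phenylprop-2-enoyl]phenyl}but-2-en-1-yl]phenyl acetate, via ortho-dienone 8 (not isolated)
Conditions: o-xylene (0.05 M, degassed), BHT (5 mol %), 140 °C, sealed tube
Reagents that add atoms: none
Why: Aromatic Claisen rearrangement ([3,3]-sigmatropic): the only free ortho carbon of the ether oxygen is C3' (the other carries the cinnamoyl group), and a chair transition state with the methyl group equatorial carries the stereochemistry suprafacially from the (S)-C–O carbon to the new (S)-diarylmethine carbon while forming the E-propenyl group, after which dienone 8 tautomerises to the hydrogen-bonded phenol.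

Step 6
Reactants: 10 tert-butyl(4-iodophenoxy)dimethylsilane; 11 prop-2-en-1-ol (allyl alcohol)
Product: 12 3-[4-(tert-butyldimethylsilyloxy)phenyl]propanal
Conditions: Pd(OAc)2 (3 mol %), Bu4NCl, NaHCO3, DMF, 45 °C
Reagents that add atoms: none
Why: Jeffery–Heck arylation of allyl alcohol: after aryl insertion at the terminal carbon, β-hydride elimination runs toward the carbinol carbon, so the saturated aldehyde is released directly under conditions mild enough for the aryl silyl ether.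

Step 7
Reactants: 12 3-[4-(tert-butyldimethylsilyloxy)phenyl]propanal
Product: 14 (3R)-1-[4-(tert-butyldimethylsilyloxy)phenyl]hex-5-en-3-ol, via borinate ester 13 (not isolated)
Conditions: (−)-Ipc2B(allyl) (1.2 equiv), Et2O, −78 °C; then HOCH2CH2NH2, rt
Reagents that add atoms: (−)-B-allyldiisopinocampheylborane, C=CCB([C@@H]1C[C@@H]2C[C@H]([C@H]1C)C2(C)C)[C@@H]1C[C@@H]2C[C@H]([C@H]1C)C2(C)C
Why: Brown asymmetric allylboration: the (+)-α-pinene-derived reagent adds through a closed chair transition state to the Si face of the aldehyde and sets C3 as R, and the non-oxidative ethanolamine work-up frees the alcohol from borinate 13 without touching the aryl silyl ether.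

Step 8
Reactants: 9 4-[(1S,2E)-1-{6-(tert-butyldimethylsilyloxy)-2-hydroxy-4-methoxy-3-[(E)-3-phenylprop-2-enoyl]phenyl}but-2-en-1-yl]phenyl acetate; 14 (3R)-1-[4-(tert-butyldimethylsilyloxy)phenyl]hex-5-en-3-ol (3 equiv)
Product: 15 4-[(1S,2E,5R)-1-{6-(tert-butyldimethylsilyloxy)-2-hydroxy-4-methoxy-3-[(E)-3-phenylprop-2-enoyl]phenyl}-7-[4-(tert-butyldimethylsilyloxy)phenyl]-5-hydroxyhept-2-en-1-yl]phenyl acetate
Conditions: RuCl2(H2IMes)(=CH-C6H4-2-OiPr) (second-generation Hoveyda–Grubbs catalyst, 10 mol %), 2,6-dichloro-1,4-benzoquinone (20 mol %), CH2Cl2, 40 °C, argon sparge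
Reagents that add atoms: none
Why: Olefin cross-metathesis: the alkylidene formed on the unhindered terminal alkene of 14 exchanges with the propenyl group of 9 (propene is purged), the disubstituted product forms E under thermodynamic control, neither stereocentre is an alkene carbon, the electron-poor chalcone C=C does not compete, and the benzoquinone suppresses ruthenium-hydride double-bond migration.

Step 9
Reactants: 15 4-[(1S,2E,5R)-1-{6-(tert-butyldimethylsilyloxy)-2-hydroxy-4-methoxy-3-[(E)-3-phenylprop-2-enoyl]phenyl}-7-[4-(tert-butyldimethylsilyloxy)phenyl]-5-hydroxyhept-2-en-1-yl]phenyl acetate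
Product: 16 target
Conditions: K2CO3 (0.5 equiv), MeOH/THF, 0 °C to rt; then pH 6 phosphate buffer
Reagents that add atoms: none
Why: Base-catalysed methanolysis (transesterification of the aryl acetate, trans-silylation of the two aryl silyl ethers) frees all phenols without acid, which could epimerise the doubly benzylic C7 or close the 2'-hydroxychalcone to a flavanone.

## Compound list

1 | (E)-4-(4-hydroxyphenyl)but-3-en-2-one | CC(=O)/C=C/c1ccc(O)cc1 | starting material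
2 | 4-[(1E)-3-oxobut-1-en-1-yl]phenyl acetate | CC(=O)/C=C/c1ccc(OC(C)=O)cc1 | intermediate
3 | 4-[(1E,3R)-3-(1,3,2-benzodioxaborol-2-yloxy)but-1-en-1-yl]phenyl acetate (formed in the flask) | C[C@@H](OB1Oc2ccccc2O1)/C=C/c1ccc(OC(C)=O)cc1 | intermediate
4 | 4-[(1E,3R)-3-hydroxybut-1-en-1-yl]phenyl acetate | C[C@@H](O)/C=C/c1ccc(OC(C)=O)cc1 | intermediate
5 | cardamonin, (E)-1-(2,4-dihydroxy-6-methoxyphenyl)-3-phenylprop-2-en-1-one | COc1cc(O)cc(O)c1C(=O)/C=C/c1ccccc1 | starting material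
6 | (E)-1-[4-(tert-butyldimethylsilyloxy)-2-hydroxy-6-methoxyphenyl]-3-phenylprop-2-en-1-one | COc1cc(O[Si](C)(C)C(C)(C)C)cc(O)c1C(=O)/C=C/c1ccccc1 | intermediate
7 | 4-[(1E,3S)-3-{5-(tert-butyldimethylsilyloxy)-3-methoxy-2-[(E)-3-phenylprop-2-enoyl]phenoxy}but-1-en-1-yl]phenyl acetate | C[C@H](Oc1cc(O[Si](C)(C)C(C)(C)C)cc(OC)c1C(=O)/C=C/c1ccccc1)/C=C/c1ccc(OC(C)=O)cc1 | intermediate
8 | (6R)-6-[(1R,2E)-1-(4-acetoxyphenyl)but-2-en-1-yl]-5-(tert-butyldimethylsilyloxy)-3-methoxy-2-[(E)-3-phenylprop-2-enoyl]cyclohexa-2,4-dien-1-one (formed in the flask; same spatial arrangement at the side-chain carbon as in 9, the descriptor differs only through CIP priorities) | COC1=C(C(=O)/C=C/c2ccccc2)C(=O)[C@H]([C@@H](/C=C/C)c2ccc(OC(C)=O)cc2)C(O[Si](C)(C)C(C)(C)C)=C1 | intermediate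
9 | 4-[(1S,2E)-1-{6-(tert-butyldimethylsilyloxy)-2-hydroxy-4-methoxy-3-[(E)-3-phenylprop-2-enoyl]phenyl}but-2-en-1-yl]phenyl acetate | COc1cc(O[Si](C)(C)C(C)(C)C)c([C@@H](/C=C/C)c2ccc(OC(C)=O)cc2)c(O)c1C(=O)/C=C/c1ccccc1 | intermediate
10 | tert-butyl(4-iodophenoxy)dimethylsilane | CC(C)(C)[Si](C)(C)Oc1ccc(I)cc1 | starting material
11 | prop-2-en-1-ol (allyl alcohol) | C=CCO | starting material
12 | 3-[4-(tert-butyldimethylsilyloxy)phenyl]propanal | O=CCCc1ccc(O[Si](C)(C)C(C)(C)C)cc1 | intermediate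
13 | (3R)-1-[4-(tert-butyldimethylsilyloxy)phenyl]hex-5-en-3-yl diisopinocampheylborinate (formed in the flask) | C=CC[C@H](OB([C@@H]1C[C@@H]2C[C@H]([C@H]1C)C2(C)C)[C@@H]1C[C@@H]2C[C@H]([C@H]1C)C2(C)C)CCc1ccc(O[Si](C)(C)C(C)(C)C)cc1 | intermediate
14 | (3R)-1-[4-(tert-butyldimethylsilyloxy)phenyl]hex-5-en-3-ol | C=CC[C@H](O)CCc1ccc(O[Si](C)(C)C(C)(C)C)cc1 | intermediate
15 | 4-[(1S,2E,5R)-1-{6-(tert-butyldimethylsilyloxy)-2-hydroxy-4-methoxy-3-[(E)-3-phenylprop-2-enoyl]phenyl}-7-[4-(tert-butyldimethylsilyloxy)phenyl]-5-hydroxyhept-2-en-1-yl]phenyl acetate | COc1cc(O[Si](C)(C)C(C)(C)C)c([C@@H](/C=C/C[C@H](O)CCc2ccc(O[Si](C)(C)C(C)(C)C)cc2)c2ccc(OC(C)=O)cc2)c(O)c1C(=O)/C=C/c1ccccc1 | intermediate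
16 | (E)-1-{2,4-dihydroxy-3-[(1S,2E,5R)-5-hydroxy-1,7-bis(4-hydroxyphenyl)hept-2-en-1-yl]-6-methoxyphenyl}-3-phenylprop-2-en-1-one | COc1cc(O)c([C@@H](/C=C/C[C@H](O)CCc2ccc(O)cc2)c2ccc(O)cc2)c(O)c1C(=O)/C=C/c1ccccc1 | target

## Step count and risks

Total step count: 9. Longest linear sequence: 6 steps (steps 1, 2, 4, 5, 8, 9). Steps 3, 6 and 7 are side branches. C7 comes from the CBS reduction through inversion (step 4) and chirality transfer (step 5), C3 from the allylboration; the minor C7 or C3 epimers are diastereomers of 16 and are removed by preparative HPLC of 16.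

**Most likely to fail, first: step 8.** The propenyl group sits next to a congested diarylmethine carbon and may be too slow, or the alkene may migrate into conjugation. The fallback moves the metathesis to an early, unhindered position and carries the full chain through the Claisen step; it sets out from 14 (and uses 6) and comes back at 16. Alcohol 14 is silylated (TBSCl, imidazole) to tert-butyl{4-[(3R)-3-(tert-butyldimethylsilyloxy)hex-5-en-1-yl]phenoxy}dimethylsilane F7. Ozonolysis (O3, CH2Cl2, −78 °C, then PPh3) gives (3R)-3-(tert-butyldimethylsilyloxy)-5-[4-(tert-butyldimethylsilyloxy)phenyl]pentanal F8. Addition of CH2=CHMgBr gives (5R)-5-(tert-butyldimethylsilyloxy)-7-[4-(tert-butyldimethylsilyloxy)phenyl]hept-1-en-3-ol F9 as a mixture of carbinol epimers, and Dess–Martin oxidation converges them to the vinyl ketone (5R)-5-(tert-butyldimethylsilyloxy)-7-[4-(tert-butyldimethylsilyloxy)phenyl]hept-1-en-3-one F10. Cross-metathesis of F10 with commercial 4-acetoxystyrene (same ruthenium catalyst as step 8) gives the enone 4-[(1E,5R)-5-(tert-butyldimethylsilyloxy)-7-[4-(tert-butyldimethylsilyloxy)phenyl]-3-oxohept-1-en-1-yl]phenyl acetate F11. CBS reduction as in step 2 gives the syn alcohol 4-[(1E,3R,5R)-5-(tert-butyldimethylsilyloxy)-3-hydroxy-7-[4-(tert-butyldimethylsilyloxy)phenyl]hept-1-en-1-yl]phenyl acetate F12. Mitsunobu coupling with 6 as in step 4 gives the inverted aryl ether 4-[(1E,3S,5R)-5-(tert-butyldimethylsilyloxy)-7-[4-(tert-butyldimethylsilyloxy)phenyl]-3-{5-(tert-butyldimethylsilyloxy)-3-methoxy-2-[(E)-3-phenylprop-2-enoyl]phenoxy}hept-1-en-1-yl]phenyl acetate F13. Claisen rearrangement as in step 5 gives 4-[(1S,2E,5R)-5-(tert-butyldimethylsilyloxy)-1-{6-(tert-butyldimethylsilyloxy)-2-hydroxy-4-methoxy-3-[(E)-3-phenylprop-2-enoyl]phenyl}-7-[4-(tert-butyldimethylsilyloxy)phenyl]hept-2-en-1-yl]phenyl acetate F14. HF·pyridine removes the three silyl groups to give 4-[(1S,2E,5R)-1-{2,6-dihydroxy-4-methoxy-3-[(E)-3-phenylprop-2-enoyl]phenyl}-5-hydroxy-7-(4-hydroxyphenyl)hept-2-en-1-yl]phenyl acetate F15, and K2CO3/MeOH as in step 9 gives 16.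

**Second: step 5.** The chalcone may not survive 140 °C (flavanone closure), or dienone 8 may undergo a second [3,3] shift to C5' before it tautomerises. The fallback rearranges at the acetophenone stage and builds the chalcone last; it sets out from 4 and comes back at 16. Commercial 1-(2,4-dihydroxy-6-methoxyphenyl)ethanone is silylated (TBSCl, imidazole) to 1-[4-(tert-butyldimethylsilyloxy)-2-hydroxy-6-methoxyphenyl]ethanone F2. Mitsunobu coupling with 4 as in step 4 gives 4-[(1E,3S)-3-{2-acetyl-5-(tert-butyldimethylsilyloxy)-3-methoxyphenoxy}but-1-en-1-yl]phenyl acetate F3. This robust ketone is rearranged in N,N-diethylaniline at 180 °C, where the amine speeds the dienone-to-phenol tautomerisation, to 4-[(1S,2E)-1-{3-acetyl-6-(tert-butyldimethylsilyloxy)-2-hydroxy-4-methoxyphenyl}but-2-en-1-yl]phenyl acetate F4. Cross-metathesis with 14 as in step 8 gives 4-[(1S,2E,5R)-1-{3-acetyl-6-(tert-butyldimethylsilyloxy)-2-hydroxy-4-methoxyphenyl}-7-[4-(tert-butyldimethylsilyloxy)phenyl]-5-hydroxyhept-2-en-1-yl]phenyl acetate F5. KOH (50% aq.) in EtOH strips the acetate and both aryl silyl ethers to give 1-{2,4-dihydroxy-3-[(1S,2E,5R)-5-hydroxy-1,7-bis(4-hydroxyphenyl)hept-2-en-1-yl]-6-methoxyphenyl}ethanone F6, which is not isolated; benzaldehyde added to the same flask gives 16 by Claisen–Schmidt condensation. This last condensation on a polyphenoxide is expected to be slow and moderate in yield.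

**Third: step 4.** The oxyphosphonium of the cinnamyl-type alcohol 4 may still ionise in part (loss of ee, SN2' ether), or the chelated phenol may react sluggishly. The fallback makes the C–O bond with an alcohol that cannot ionise and attaches the aryl group afterwards; it sets out from 6 and comes back at 7. Mitsunobu coupling of 6 with commercial (R)-but-3-en-2-ol (PPh3, DIAD, PhMe, 0 °C) gives, with inversion, (E)-1-{2-[(2S)-but-3-en-2-yloxy]-4-(tert-butyldimethylsilyloxy)-6-methoxyphenyl}-3-phenylprop-2-en-1-one F1. E-selective cross-metathesis of its terminal alkene with commercial 4-acetoxystyrene (3 equiv, same ruthenium catalyst as step 8, CH2Cl2, 40 °C) gives 7 without touching the stereocentre.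

## Further compounds

F1 | step 4 | (E)-1-{2-[(2S)-but-3-en-2-yloxy]-4-(tert-butyldimethylsilyloxy)-6-methoxyphenyl}-3-phenylprop-2-en-1-one | C=C[C@H](C)Oc1cc(O[Si](C)(C)C(C)(C)C)cc(OC)c1C(=O)/C=C/c1ccccc1
F2 | step 5 | 1-[4-(tert-butyldimethylsilyloxy)-2-hydroxy-6-methoxyphenyl]ethanone | CC(=O)c1c(O)cc(O[Si](C)(C)C(C)(C)C)cc1OC
F3 | step 5 | 4-[(1E,3S)-3-{2-acetyl-5-(tert-butyldimethylsilyloxy)-3-methoxyphenoxy}but-1-en-1-yl]phenyl acetate | C[C@H](Oc1cc(O[Si](C)(C)C(C)(C)C)cc(OC)c1C(C)=O)/C=C/c1ccc(OC(C)=O)cc1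
F4 | step 5 | 4-[(1S,2E)-1-{3-acetyl-6-(tert-butyldimethylsilyloxy)-2-hydroxy-4-methoxyphenyl}but-2-en-1-yl]phenyl acetate | COc1cc(O[Si](C)(C)C(C)(C)C)c([C@@H](/C=C/C)c2ccc(OC(C)=O)cc2)c(O)c1C(C)=O
F5 | step 5 | 4-[(1S,2E,5R)-1-{3-acetyl-6-(tert-butyldimethylsilyloxy)-2-hydroxy-4-methoxyphenyl}-7-[4-(tert-butyldimethylsilyloxy)phenyl]-5-hydroxyhept-2-en-1-yl]phenyl acetate | COc1cc(O[Si](C)(C)C(C)(C)C)c([C@@H](/C=C/C[C@H](O)CCc2ccc(O[Si](C)(C)C(C)(C)C)cc2)c2ccc(OC(C)=O)cc2)c(O)c1C(C)=O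
F6 | step 5 | 1-{2,4-dihydroxy-3-[(1S,2E,5R)-5-hydroxy-1,7-bis(4-hydroxyphenyl)hept-2-en-1-yl]-6-methoxyphenyl}ethanone | COc1cc(O)c([C@@H](/C=C/C[C@H](O)CCc2ccc(O)cc2)c2ccc(O)cc2)c(O)c1C(C)=O
F7 | step 8 | tert-butyl{4-[(3R)-3-(tert-butyldimethylsilyloxy)hex-5-en-1-yl]phenoxy}dimethylsilane | C=CC[C@H](O[Si](C)(C)C(C)(C)C)CCc1ccc(O[Si](C)(C)C(C)(C)C)cc1
F8 | step 8 | (3R)-3-(tert-butyldimethylsilyloxy)-5-[4-(tert-butyldimethylsilyloxy)phenyl]pentanal | O=CC[C@H](O[Si](C)(C)C(C)(C)C)CCc1ccc(O[Si](C)(C)C(C)(C)C)cc1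
F9 | step 8 | (5R)-5-(tert-butyldimethylsilyloxy)-7-[4-(tert-butyldimethylsilyloxy)phenyl]hept-1-en-3-ol, both C3 epimers | C=CC(O)C[C@H](O[Si](C)(C)C(C)(C)C)CCc1ccc(O[Si](C)(C)C(C)(C)C)cc1
F10 | step 8 | (5R)-5-(tert-butyldimethylsilyloxy)-7-[4-(tert-butyldimethylsilyloxy)phenyl]hept-1-en-3-one | C=CC(=O)C[C@H](O[Si](C)(C)C(C)(C)C)CCc1ccc(O[Si](C)(C)C(C)(C)C)cc1
F11 | step 8 | 4-[(1E,5R)-5-(tert-butyldimethylsilyloxy)-7-[4-(tert-butyldimethylsilyloxy)phenyl]-3-oxohept-1-en-1-yl]phenyl acetate | CC(=O)Oc1ccc(/C=C/C(=O)C[C@H](O[Si](C)(C)C(C)(C)C)CCc2ccc(O[Si](C)(C)C(C)(C)C)cc2)cc1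
F12 | step 8 | 4-[(1E,3R,5R)-5-(tert-butyldimethylsilyloxy)-3-hydroxy-7-[4-(tert-butyldimethylsilyloxy)phenyl]hept-1-en-1-yl]phenyl acetate | CC(=O)Oc1ccc(/C=C/[C@H](O)C[C@H](O[Si](C)(C)C(C)(C)C)CCc2ccc(O[Si](C)(C)C(C)(C)C)cc2)cc1
F13 | step 8 | 4-[(1E,3S,5R)-5-(tert-butyldimethylsilyloxy)-7-[4-(tert-butyldimethylsilyloxy)phenyl]-3-{5-(tert-butyldimethylsilyloxy)-3-methoxy-2-[(E)-3-phenylprop-2-enoyl]phenoxy}hept-1-en-1-yl]phenyl acetate | CC(=O)Oc1ccc(/C=C/[C@@H](Oc2cc(O[Si](C)(C)C(C)(C)C)cc(OC)c2C(=O)/C=C/c2ccccc2)C[C@H](O[Si](C)(C)C(C)(C)C)CCc2ccc(O[Si](C)(C)C(C)(C)C)cc2)cc1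
F14 | step 8 | 4-[(1S,2E,5R)-5-(tert-butyldimethylsilyloxy)-1-{6-(tert-butyldimethylsilyloxy)-2-hydroxy-4-methoxy-3-[(E)-3-phenylprop-2-enoyl]phenyl}-7-[4-(tert-butyldimethylsilyloxy)phenyl]hept-2-en-1-yl]phenyl acetate | COc1cc(O[Si](C)(C)C(C)(C)C)c([C@@H](/C=C/C[C@H](O[Si](C)(C)C(C)(C)C)CCc2ccc(O[Si](C)(C)C(C)(C)C)cc2)c2ccc(OC(C)=O)cc2)c(O)c1C(=O)/C=C/c1ccccc1
F15 | step 8 | 4-[(1S,2E,5R)-1-{2,6-dihydroxy-4-methoxy-3-[(E)-3-phenylprop-2-enoyl]phenyl}-5-hydroxy-7-(4-hydroxyphenyl)hept-2-en-1-yl]phenyl acetate | COc1cc(O)c([C@@H](/C=C/C[C@H](O)CCc2ccc(O)cc2)c2ccc(OC(C)=O)cc2)c(O)c1C(=O)/C=C/c1ccccc1
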